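**Retrosynthetic overview**
1. The target comes from alcohol 16 by esterification at O9; the 9α-OH comes from hydride reduction of a C9 ketone, and the 8α-OAc from acetate displacement of an 8β-bromide.
2. The 7β-isopropenyl group comes from a catalyst-controlled 1,4-addition to the decalin enone 10 (C7=C8, C9=O).
3. Key disconnection: ring B of 10 is made by a one-carbon ring expansion (siloxycyclopropane opening) of the cyclopentanone of hydrindanone 6; the inserted carbon is C8 and the enone appears in the same operation.
4. The hydrindane carrying the cis C4/C5 methyl pair comes from an asymmetric Michael/aldol annulation of 3-methylcyclopentane-1,2-dione with (E)-pent-3-en-2-one.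
5. Ring order: five-membered ring (bought), then ring A (annulation), then ring B by expansion from five to six members.

Convention and assumption: eremophilane locants are used throughout (ring A = C1–C5, C10; ring B = C5–C10; in the hydrindanes C8 is still missing; β = face of the C5 methyl). The antipode of the amine in step 1 and the facial sense of (S)-BINAP in step 6 are assigned by analogy and would be confirmed on the first run.

**Step 1**
Reactants: 1 3-methylcyclopentane-1,2-dione; 2 (E)-pent-3-en-2-one
Product: 4 (3aR,4S)-3a,4-dimethyl-2,3,3a,4-tetrahydro-1H-indene-1,6(5H)-dione, via Michael adduct 3 (not isolated)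
Conditions: 9-amino-9-deoxy-epi-quinidine (20 mol%; the quinine-derived pseudo-enantiomer if the sense is opposite), 2-fluorobenzoic acid (40 mol%), toluene, 25 °C; then 4 Å MS, 70 °C
Reagents that add atoms: none
Why: Proposed new method: the primary amine condenses with 2 to a chiral (E)-iminium ion while its quinuclidine nitrogen hydrogen-bonds the acidic enol of 1, so the enol carbon C3 adds to the β-carbon in a compact transition state that fixes C4 (iminium face) and the quaternary C5 (cis-dimethyl pair, as in base-mediated annulations with pent-3-en-2-one), after which the methyl-ketone enamine closes ring A by aldol condensation onto the neighbouring ring carbonyl; the closest known reactions are primary-amine-catalysed asymmetric Michael additions and Robinson annulations of 1,3-dicarbonyl pronucleophiles with enones and organocatalytic Michael additions of unsubstituted cyclic 1,2-diones, whereas a 3-alkyl-1,2-dione building a quaternary centre on a β-substituted enone has not been shown.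

**Step 2**
Reactants: 4
Product: 5 (3aR,4S,7aS)-3a,4-dimethylhexahydro-1H-indene-1,6(2H)-dione
Conditions: H2 (1 atm), Pd/C (5 mol%), EtOAc, 25 °C; then DBU (5 mol%), 25 °C
Reagents that add atoms: none
Why: Catalytic hydrogenation saturates the electron-poor ene-dione C=C bond without touching the ketones, and the ring-fusion hydrogen (α to the cyclopentanone carbonyl) equilibrates to the more stable cis-hydrindanone.

**Step 3**
Reactants: 5
Product: 6 (3a'R,4'S,7a'S)-3a',4'-dimethylhexahydrospiro[[1,3]dioxolane-2,6'-inden]-1'(2'H)-one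
Conditions: HOCH2CH2OH (1.5 equiv), PPTS (10 mol%), benzene, reflux (Dean–Stark)
Reagents that add atoms: ethylene glycol, OCCO
Why: Selective ketalization, since the unhindered cyclohexanone carbonyl (C2) forms the dioxolane far more readily than the cyclopentanone carbonyl next to the ring fusion, as in 3,17-diketo steroids.

**Step 4**
Reactants: 6
Product: 8 siloxycyclopropane of 6 (CH2 bridging C9 and C7; C9 bears OSiMe3), via silyl enol ether 7 (not isolated)
Conditions: LiN(i-Pr)2, THF, −78 °C; Me3SiCl; then Zn–Cu couple, CH2I2, Et2O, reflux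
Reagents that add atoms: chlorotrimethylsilane, C[Si](C)(C)Cl; diiodomethane, ICI
Why: Kinetic enolization takes the CH2 (C7) and not the ring-fusion CH, and Simmons–Smith cyclopropanation of the electron-rich silyl enol ether places the future C8 on the C9–C7 bond; the two new cyclopropane stereocentres are destroyed in step 5.

**Step 5**
Reactants: 8
Product: 10 (4S,5R,10S)-2,2-(ethylenedioxy)-4,5-dimethyl-cis-decal-7-en-9-one, via chloro ketone 9 (not isolated)
Conditions: FeCl3 (2.2 equiv), pyridine (1 equiv), DMF, 0 °C; then NaOAc, MeOH, 65 °C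
Reagents that add atoms: none
Why: Ito–Saegusa ring expansion, in which FeCl3 oxidizes the siloxycyclopropane to an alkoxy radical, β-scission of the internal bond enlarges the five-membered ring to six with chlorine transfer to C7, and acetate-induced loss of HCl gives the C7=C8 enone exactly where the isopropenyl group is needed.

**Step 6**
Reactants: 10; 11 prop-1-en-2-ylboronic acid
Product: 12 (4S,5R,7S,10S)-2,2-(ethylenedioxy)eremophil-11-en-9-one
Conditions: [Rh(cod)OH]2 (2.5 mol%), (S)-BINAP (6 mol%), dioxane/H2O 10:1, 40 °C; then K2CO3, MeOH, 25 °C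
Reagents that add atoms: none
Why: Hayashi–Miyaura rhodium-catalysed asymmetric 1,4-addition under catalyst control, (S)-BINAP delivering the alkenyl group to the enone face that gives (S)-3-substituted cyclohexanones (here the β face of C7), after which carbonate equilibrates C10 through the C9 enolate to the cis-decalin, the only fusion in which the 7β-isopropenyl group is equatorial and not syn-axial to the C5 methyl.

**Step 7**
Reactants: 12
Product: 14 (4S,5R,7R,8R,10S)-8α-acetoxy-2,2-(ethylenedioxy)eremophil-11-en-9-one, via bromo ketone 13 (not isolated)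
Conditions: LiN(SiMe3)2, THF, −78 °C; NBS, −78 °C; then CsOAc, 18-crown-6, DMF, 0 to 25 °C
Reagents that add atoms: cesium acetate, CC(=O)[O-].[Cs+]
Why: Kinetic enolate formation at C8 and axial bromination on the convex β face are followed by SN2 displacement of the activated α-bromo ketone by acetate with inversion, which gives the equatorial 8α-acetate trans to the isopropenyl group.

**Step 8**
Reactants: 14
Product: 16 (4S,5R,7R,8R,9S,10S)-8α-acetoxy-9α-hydroxyeremophil-11-en-2-one, via ketal alcohol 15 (not isolated)
Conditions: Li[HB(s-Bu)3], THF, −78 °C; then 2 M HCl, THF, 25 °C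
Reagents that add atoms: water, O
Why: Diastereoselective ketone reduction, because axial approach to C9 is blocked by the syn-axial C4 of the cis-decalin so the bulky hydride enters from the convex β face and gives the axial 9α-alcohol cis to the acetate, and aqueous acid then hydrolyses the dioxolane (acetal deprotection).

**Step 9**
Reactants: 16; 17 3-methylbut-2-enoyl chloride
Product: 18 (4S,5R,7R,8R,9S,10S)-8α-acetoxy-9α-(3-methylbut-2-enoyloxy)eremophil-11-en-2-one
Conditions: pyridine, DMAP (20 mol%), CH2Cl2, 0 to 25 °C
Reagents that add atoms: none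
Why: DMAP-catalysed esterification of the hindered axial alcohol with the acid chloride, with pyridine instead of a trialkylamine to avoid deconjugation of the senecioyl unit through its vinylketene; no stereocentre is affected.

**Compound list**
1 | 3-methylcyclopentane-1,2-dione | CC1CCC(=O)C1=O | starting material
2 | (E)-pent-3-en-2-one | C/C=C/C(C)=O | starting material
3 | (3R)-3-methyl-3-[(2S)-4-oxopentan-2-yl]cyclopentane-1,2-dione | C1C[C@@]([C@@H](C)CC(C)=O)(C)C(=O)C1=O | intermediate (not isolated)
4 | (3aR,4S)-3a,4-dimethyl-2,3,3a,4-tetrahydro-1H-indene-1,6(5H)-dione | C1C[C@@]2(C)C(=CC(=O)C[C@@H]2C)C1=O | intermediate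
5 | (3aR,4S,7aS)-3a,4-dimethylhexahydro-1H-indene-1,6(2H)-dione (cis-fused) | C1C[C@@]2(C)[C@H](CC(=O)C[C@@H]2C)C1=O | intermediate
6 | 5 with the six-ring carbonyl (C2) as 1,3-dioxolane, cyclopentanone free | C1C[C@@]2(C)[C@H](CC3(OCCO3)C[C@@H]2C)C1=O | intermediate
7 | trimethylsilyl enol ether of 6 (C9(OSiMe3)=C7) | C[Si](C)(C)OC1=CC[C@@]2(C)[C@@H]1CC1(OCCO1)C[C@@H]2C | intermediate (not isolated)
8 | siloxycyclopropane of 6 (CH2 across C9–C7, OSiMe3 on C9; mixture at the cyclopropane carbons) | C12C[C@@]3(C)[C@H](CC4(OCCO4)C[C@@H]3C)C1(O[Si](C)(C)C)C2 | intermediate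
9 | 7-chloro-2,2-(ethylenedioxy)-4β,5β-dimethyl-10βH-decalin-9-one (mixture at C7) | ClC1C[C@@]2(C)[C@H](CC3(OCCO3)C[C@@H]2C)C(=O)C1 | intermediate (not isolated)
10 | (4S,5R,10S)-2,2-(ethylenedioxy)-4,5-dimethyl-cis-decal-7-en-9-one | C1=CC[C@@]2(C)[C@H](CC3(OCCO3)C[C@@H]2C)C1=O | intermediate
11 | prop-1-en-2-ylboronic acid | CC(=C)B(O)O | starting material
12 | (4S,5R,7S,10S)-2,2-(ethylenedioxy)eremophil-11-en-9-one (7β-isopropenyl, 10βH) | C=C(C)[C@H]1C[C@@]2(C)[C@H](CC3(OCCO3)C[C@@H]2C)C(=O)C1 | intermediate
13 | (4S,5R,7R,8S,10S)-8β-bromo-2,2-(ethylenedioxy)eremophil-11-en-9-one | C=C(C)[C@H]1C[C@@]2(C)[C@H](CC3(OCCO3)C[C@@H]2C)C(=O)[C@H]1Br | intermediate (not isolated)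
14 | (4S,5R,7R,8R,10S)-8α-acetoxy-2,2-(ethylenedioxy)eremophil-11-en-9-one | C=C(C)[C@H]1C[C@@]2(C)[C@H](CC3(OCCO3)C[C@@H]2C)C(=O)[C@@H]1OC(C)=O | intermediate
15 | (4S,5R,7R,8R,9S,10S)-8α-acetoxy-2,2-(ethylenedioxy)eremophil-11-en-9α-ol | C=C(C)[C@H]1C[C@@]2(C)[C@H](CC3(OCCO3)C[C@@H]2C)[C@H](O)[C@@H]1OC(C)=O | intermediate (not isolated)
16 | (4S,5R,7R,8R,9S,10S)-8α-acetoxy-9α-hydroxyeremophil-11-en-2-one | C=C(C)[C@H]1C[C@@]2(C)[C@H](CC(=O)C[C@@H]2C)[C@H](O)[C@@H]1OC(C)=O | intermediate
17 | 3-methylbut-2-enoyl chloride | CC(C)=CC(Cl)=O | starting material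
18 | (4S,5R,7R,8R,9S,10S)-8α-acetoxy-9α-(3-methylbut-2-enoyloxy)eremophil-11-en-2-one (4β,5β-dimethyl, 7β-isopropenyl, 10βH) | C=C(C)[C@H]1C[C@@]2(C)[C@H](CC(=O)C[C@@H]2C)[C@H](OC(=O)C=C(C)C)[C@@H]1OC(C)=O | target

**Totals**
Total step count: 9. Longest linear sequence: 9 steps (1 to 18).

**Steps most likely to fail, with fallbacks**

Step 1 (the proposed annulation). The enol of 1 may add too slowly to the β-methyl enone, or with poor control at the quaternary centre. The fallback is known chemistry and sets out from 1. Palladium-catalysed asymmetric O-allylation of the diosphenol (Pd2(dba)3, chiral bis-phosphine ligand of the Trost type) with the methyl carbonate of (E)-pent-3-en-2-ol gives 3-methyl-2-{[(2R,3E)-pent-3-en-2-yl]oxy}cyclopent-2-en-1-one F1. Claisen rearrangement (toluene, 110 °C) through the chair transition state, with the ether methyl equatorial, transfers that stereocentre to the vicinal quaternary and tertiary carbons of (3R)-3-methyl-3-[(2S,3E)-pent-3-en-2-yl]cyclopentane-1,2-dione F2. Wacker-type oxidation (Pd(OAc)2, benzoquinone, HBF4, MeCN/H2O) puts the carbonyl on the olefin carbon remote from the diketone and gives 3, where the fallback comes back to the route. Compound 3 is then cyclized to 4 with pyrrolidinium acetate as in the second stage of step 1.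

Step 5 (ring expansion). FeCl3 may cleave the dioxolane, or the radical opening may give some non-expanded α-methylene ketone. The fallback sets out from 6 and inserts the carbon by a polar 1,2-shift instead. Me3SiCHN2 with Me3Al (CH2Cl2, −78 °C), with migration of the less substituted α-carbon and protodesilylation on work-up, gives the saturated ring-expanded ketone (4S,5R,10S)-2,2-(ethylenedioxy)-4,5-dimethyl-cis-decalin-9-one F3. Dehydrogenation of its kinetic enolate (LiN(i-Pr)2, then N-tert-butylbenzenesulfinimidoyl chloride, −78 °C) gives 10, where the fallback comes back to the route.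

Step 7 (C8 oxygenation). Acetate may eliminate HBr from 13 instead of substituting, or the bromide may form as a mixture. The fallback sets out from 12 and brings in the oxygen as an electrophile, then inverts it. Hydroxylation of the C8 enolate (LiN(i-Pr)2, then 2-(phenylsulfonyl)-3-phenyloxaziridine) on the convex face gives (4S,5R,7R,8S,10S)-2,2-(ethylenedioxy)-8β-hydroxyeremophil-11-en-9-one F4. Mitsunobu reaction with acetic acid (PPh3, DIAD, THF) inverts C8 and gives 14, where the fallback comes back to the route.

Further compounds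
F1 | step 1 | 3-methyl-2-{[(2R,3E)-pent-3-en-2-yl]oxy}cyclopent-2-en-1-one | C/C=C/[C@@H](C)OC1=C(C)CCC1=O
F2 | step 1 | (3R)-3-methyl-3-[(2S,3E)-pent-3-en-2-yl]cyclopentane-1,2-dione | C1C[C@@]([C@@H](C)/C=C/C)(C)C(=O)C1=O
F3 | step 5 | (4S,5R,10S)-2,2-(ethylenedioxy)-4,5-dimethyl-cis-decalin-9-one | C1C[C@@]2(C)[C@H](CC3(OCCO3)C[C@@H]2C)C(=O)C1
F4 | step 7 | (4S,5R,7R,8S,10S)-2,2-(ethylenedioxy)-8β-hydroxyeremophil-11-en-9-one | C=C(C)[C@H]1C[C@@]2(C)[C@H](CC3(OCCO3)C[C@@H]2C)C(=O)[C@H]1O
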